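Ring A is disconnected at C4a–C5, C5–C6 and C7–C8. The feature exploited is the contiguous oxygen–prenyl–oxygen array on C5, C6 and C7 of ring A together with its C4a–C8a edge shared with pyranone ring C: a ketene supplies C5 and an ynol ether supplies C6 and C7. One photochemical–thermal operation (Wolff rearrangement, [2+2] cycloaddition, cyclobutenone opening, 6π-electrocyclization) builds ring A on a finished 3-aryl-4-pyranone, leaving 5-OH free and 7-OH silylated. The precursor is a 2-(diazoacetyl)-5-aryl-4-pyranone made from comenic acid by Suzuki coupling. C8 is then formylated and homologated, and the (R)-carbinol is set by asymmetric isopropenylation.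

Key step: step 8

Remark: the stereodescriptor in the given SMILES corresponds to (R) at the side-chain carbinol carbon, and this configuration is the one targeted; the commercial pinacol ester of 4-hydroxyphenylboronic acid is used as the boron component because it silylates cleanly.

Step 1
Reactants: 1 comenic acid (5-hydroxy-4-oxo-4H-pyran-2-carboxylic acid)
Product: 2 methyl 5-hydroxy-4-oxo-4H-pyran-2-carboxylate
Conditions: MeOH, H2SO4 (cat.), reflux
Reagents that add atoms: methanol, CO
Why: Fischer esterification in excess methanol converts only the carboxylic acid and leaves the enolic 5-OH and the pyranone untouched.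

Step 2
Reactants: 2 methyl 5-hydroxy-4-oxo-4H-pyran-2-carboxylate
Product: 3 methyl 4-oxo-5-(trifluoromethylsulfonyloxy)-4H-pyran-2-carboxylate
Conditions: Tf2O, pyridine, CH2Cl2, −20 → 0 °C
Reagents that add atoms: trifluoromethanesulfonic anhydride, O=S(=O)(OS(=O)(=O)C(F)(F)F)C(F)(F)F
Why: O-sulfonylation of the acidic enolic hydroxyl of a 3-hydroxy-4-pyranone gives the pyranonyl triflate, the usual electrophile for cross-coupling at this position.

Step 3
Reactants: 4 4-(4,4,5,5-tetramethyl-1,3,2-dioxaborolan-2-yl)phenol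
Product: 5 triisopropyl[4-(4,4,5,5-tetramethyl-1,3,2-dioxaborolan-2-yl)phenoxy]silane
Conditions: i-Pr3SiCl, imidazole, DMF, rt
Reagents that add atoms: chlorotriisopropylsilane, CC(C)[Si](Cl)(C(C)C)C(C)C
Why: Imidazole-promoted silylation of a phenol leaves the pinacol boronate intact and installs a silyl ether that should tolerate mild base, diazomethane and light and leave with fluoride at the end.

Step 4
Reactants: 3 methyl 4-oxo-5-(trifluoromethylsulfonyloxy)-4H-pyran-2-carboxylate; 5 triisopropyl[4-(4,4,5,5-tetramethyl-1,3,2-dioxaborolan-2-yl)phenoxy]silane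
Product: 6 methyl 4-oxo-5-[4-(triisopropylsilyloxy)phenyl]-4H-pyran-2-carboxylate
Conditions: Pd(PPh3)4 (5 mol %), K3PO4, 1,4-dioxane, H2O (3 equiv), 80 °C
Reagents that add atoms: none
Why: Suzuki–Miyaura coupling: the electron-poor enol triflate adds readily to zerovalent palladium and the boronate transmetalates under phosphate activation with too little water to hydrolyse the ester or the silyl ether.

Step 5
Reactants: 6 methyl 4-oxo-5-[4-(triisopropylsilyloxy)phenyl]-4H-pyran-2-carboxylate
Product: 7 4-oxo-5-[4-(triisopropylsilyloxy)phenyl]-4H-pyran-2-carboxylic acid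
Conditions: LiOH·H2O (1.2 equiv), THF/H2O, 0 °C; then 1 M HCl to pH 3
Reagents that add atoms: lithium hydroxide, [Li+].[OH-] (hydroxyl oxygen of the acid)
Why: Saponification of this activated heteroaryl ester at 0 °C with a slight excess of hydroxide should be faster than attack on the pyranone ring or on the hindered aryl silyl ether.

Step 6
Reactants: 7 4-oxo-5-[4-(triisopropylsilyloxy)phenyl]-4H-pyran-2-carboxylic acid
Product: 9 2-diazo-1-{4-oxo-5-[4-(triisopropylsilyloxy)phenyl]-4H-pyran-2-yl}ethanone, via acid chloride 8 (not isolated)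
Conditions: (COCl)2, DMF (cat.), CH2Cl2, 0 °C → rt, evaporate; CH2N2 (3 equiv), Et2O/THF, 0 °C
Reagents that add atoms: diazomethane, C=[N+]=[N-] (oxalyl chloride, O=C(Cl)C(=O)Cl, supplies only the chlorine of 8)
Why: Acid chloride formation followed by C-acylation of diazomethane (first stage of the Arndt–Eistert sequence) gives the diazomethyl ketone, a second equivalent of diazomethane removing the HCl.

Step 7
Reactants: 10 ethyl 4-methylpent-3-enoate
Product: 13 triisopropyl[(5-methylhex-4-en-1-yn-1-yl)oxy]silane, via dibromoenolate 11 (not isolated), via lithium ynolate 12 (not isolated)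
Conditions: CH2Br2, lithium 2,2,6,6-tetramethylpiperidide, THF, −78 °C; n-BuLi, −78 → 0 °C; i-Pr3SiCl, −78 °C → rt
Reagents that add atoms: dibromomethane, BrCBr (alkyne carbon C2); chlorotriisopropylsilane, CC(C)[Si](Cl)(C(C)C)C(C)C
Why: Kowalski ester homologation: LiCHBr2 adds to the ester, bromine–lithium exchange on the dibromoenolate triggers a carbenoid 1,2-shift to the ynolate, and the bulky silyl chloride silylates it on oxygen to give a thermally robust ynol ether.

Step 8
Reactants: 9 2-diazo-1-{4-oxo-5-[4-(triisopropylsilyloxy)phenyl]-4H-pyran-2-yl}ethanone; 13 triisopropyl[(5-methylhex-4-en-1-yn-1-yl)oxy]silane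
Product: 18 5-hydroxy-6-(3-methylbut-2-enyl)-7-(triisopropylsilyloxy)-3-[4-(triisopropylsilyloxy)phenyl]-4H-chromen-4-one, via pyranonylketene 14 (not isolated), via cyclobutenone 15 (not isolated), via dienylketene 16 (not isolated), via 4aH-dienone 17 (not isolated)
Conditions: 13 (1.5 equiv), ClCH2CH2Cl (degassed), hν (365 nm, Pyrex), rt; then 80 °C
Reagents that add atoms: none
Why: Proposed new method: Irradiation at 365 nm addresses only the diazo n→π* absorption, so N2 is lost with 1,2-shift of the pyranonyl group (Wolff rearrangement) to ketene 14, which the electron-rich ynol ether 13 captures in a [2+2] cycloaddition (C5–C6 and C7–C8 bonds) to give cyclobutenone 15. At 80 °C the four-membered ring opens by thermal conrotatory 4π-electron electrocyclic cleavage to dienylketene 16, and ring A is closed by thermal disrotatory 6π-electron electrocyclization of the ketene carbon onto pyranone C3 (C4a–C5 bond), after which dienone 17 enolizes to the hydrogen-bonded C5 phenol. The closest known reaction type is the photochemical diazoketone–siloxyalkyne benzannulation of aryl, heteroaryl and alkenyl diazomethyl ketones; new here is a cross-conjugated 4-pyranone as the unsaturated arm, which is reasonable because its C2=C3 bond is an enol-ether-type alkene with little aromatic stabilization to lose. No stereocenter is created, since the sp3 carbons of 15 and 17 are racemic and disappear on ring opening and aromatization. The selectivity needed is the orientation of the [2+2] event (prenyl-bearing carbon to the ketene carbonyl carbon), secured by the polarization of the ynol ether whose carbon remote from oxygen is the nucleophile, and the site of ring closure, secured because C2=C3 is the only π bond conjugated with the ketene terminus. Competing pyranone photochemistry is held back by the long wavelength and ketene dimerization by the excess of 13.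

Step 9
Reactants: 18 5-hydroxy-6-(3-methylbut-2-enyl)-7-(triisopropylsilyloxy)-3-[4-(triisopropylsilyloxy)phenyl]-4H-chromen-4-one
Product: 19 5-methoxy-6-(3-methylbut-2-enyl)-7-(triisopropylsilyloxy)-3-[4-(triisopropylsilyloxy)phenyl]-4H-chromen-4-one
Conditions: MeOH, PPh3, DIAD, THF, 0 °C → rt
Reagents that add atoms: methanol, CO (methyl carbon only)
Why: Mitsunobu etherification methylates the only free, chelated 5-OH under neutral conditions that cannot cleave or scramble the two aryl silyl ethers, so the oxygen differentiation created in step 8 is used directly.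

Step 10
Reactants: 19 5-methoxy-6-(3-methylbut-2-enyl)-7-(triisopropylsilyloxy)-3-[4-(triisopropylsilyloxy)phenyl]-4H-chromen-4-one
Product: 20 7-hydroxy-5-methoxy-6-(3-methylbut-2-enyl)-3-[4-(triisopropylsilyloxy)phenyl]-4H-chromen-4-one
Conditions: K2CO3 (1.0 equiv), MeOH/THF, 0 °C; AcOH quench
Reagents that add atoms: none
Why: Base-mediated methanolysis of aryl silyl ethers follows the leaving-group ability of the phenoxide, so the 7-O-silyl group, para to the C4 carbonyl and thus a vinylogous silyl ester, should cleave well before the ordinary 4'-O-silyl ether.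

Step 11
Reactants: 20 7-hydroxy-5-methoxy-6-(3-methylbut-2-enyl)-3-[4-(triisopropylsilyloxy)phenyl]-4H-chromen-4-one
Product: 22 7-hydroxy-5-methoxy-6-(3-methylbut-2-enyl)-4-oxo-3-[4-(triisopropylsilyloxy)phenyl]-4H-chromene-8-carbaldehyde, via 8-hydroxymethyl phenol 21 (not isolated)
Conditions: MgCl2, Et3N, (CH2O)n, MeCN, reflux; 1 M HCl work-up
Reagents that add atoms: paraformaldehyde (formaldehyde), C=O
Why: Magnesium-mediated ortho-formylation of phenols (Casnati–Skattebøl reaction): the magnesium phenoxide delivers formaldehyde to C8, the only free ortho position and one activated by the para methoxy group, and a second formaldehyde oxidizes the hydroxymethyl intermediate by hydride transfer under conditions harmless to the prenyl group.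

Step 12
Reactants: 22 7-hydroxy-5-methoxy-6-(3-methylbut-2-enyl)-4-oxo-3-[4-(triisopropylsilyloxy)phenyl]-4H-chromene-8-carbaldehyde
Product: 23 5-methoxy-6-(3-methylbut-2-enyl)-4-oxo-7-(triisopropylsilyloxy)-3-[4-(triisopropylsilyloxy)phenyl]-4H-chromene-8-carbaldehyde
Conditions: i-Pr3SiOTf, 2,6-lutidine, CH2Cl2, 0 °C
Reagents that add atoms: triisopropylsilyl trifluoromethanesulfonate, CC(C)[Si](OS(=O)(=O)C(F)(F)F)(C(C)C)C(C)C
Why: The silyl triflate is reactive enough to silylate the hindered, hydrogen-bonded phenol, which must be capped so that the homologated aldehyde cannot close to a benzofuran.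

Step 13
Reactants: 23 5-methoxy-6-(3-methylbut-2-enyl)-4-oxo-7-(triisopropylsilyloxy)-3-[4-(triisopropylsilyloxy)phenyl]-4H-chromene-8-carbaldehyde
Product: 25 2-{5-methoxy-6-(3-methylbut-2-enyl)-4-oxo-7-(triisopropylsilyloxy)-3-[4-(triisopropylsilyloxy)phenyl]-4H-chromen-8-yl}acetaldehyde, via methyl enol ether 24 (not isolated)
Conditions: Ph3P(CH2OMe)Cl, KN(SiMe3)2, THF, 0 °C; 23, −78 → 0 °C; then 2 M HCl, THF, rt
Reagents that add atoms: (methoxymethyl)triphenylphosphonium chloride, [Cl-].COC[P+](c1ccccc1)(c1ccccc1)c1ccccc1 (aldehyde carbon); water, O (aldehyde oxygen)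
Why: Wittig methoxymethylenation of the aldehyde, which reacts far faster than the chromone carbonyl, followed by acid hydrolysis of the enol ether is the standard one-carbon homologation to an arylacetaldehyde, and dilute acid should leave the aryl silyl ethers and the prenyl group alone.

Step 14
Reactants: 25 2-{5-methoxy-6-(3-methylbut-2-enyl)-4-oxo-7-(triisopropylsilyloxy)-3-[4-(triisopropylsilyloxy)phenyl]-4H-chromen-8-yl}acetaldehyde
Product: 26 8-[(2R)-2-hydroxy-3-methylbut-3-enyl]-5-methoxy-6-(3-methylbut-2-enyl)-7-(triisopropylsilyloxy)-3-[4-(triisopropylsilyloxy)phenyl]-4H-chromen-4-one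
Conditions: 2-iodopropene, CrCl2 (10 mol %), N-[2-(4-isopropyl-4,5-dihydro-1,3-oxazol-2-yl)-6-methylphenyl]methanesulfonamide (single antipode, 12 mol %), 1,8-bis(dimethylamino)naphthalene (12 mol %), NiCl2(2,9-dimethyl-1,10-phenanthroline) (2 mol %), Mn powder, Zr(C5H5)2Cl2, LiCl, MeCN, rt
Reagents that add atoms: 2-iodopropene, C=C(C)I
Why: Catalytic asymmetric Nozaki–Hiyama–Kishi alkenylation: the ligand-bound alkenylchromium species (trivalent chromium) adds only to the aldehyde under non-basic conditions that do not enolize it, and the stereocenter is set by reagent control, the ligand antipode being chosen (by Mosher ester analysis of a first small run) to deliver the 2-propenyl group to the Si face, which gives (R).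

Step 15
Reactants: 26 8-[(2R)-2-hydroxy-3-methylbut-3-enyl]-5-methoxy-6-(3-methylbut-2-enyl)-7-(triisopropylsilyloxy)-3-[4-(triisopropylsilyloxy)phenyl]-4H-chromen-4-one
Product: 27 7-hydroxy-8-[(2R)-2-hydroxy-3-methylbut-3-enyl]-3-(4-hydroxyphenyl)-5-methoxy-6-(3-methylbut-2-enyl)-4H-chromen-4-one
Conditions: Bu4NF (2.5 equiv), AcOH (2.5 equiv), THF, 0 °C → rt
Reagents that add atoms: none
Why: Buffered fluoride removes both aryl silyl ethers without acid, so the ortho-prenyl phenol cannot cyclize and the allylic carbinol stereocenter is not touched.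

Compound list
1 | comenic acid (5-hydroxy-4-oxo-4H-pyran-2-carboxylic acid) | O=C(O)c1cc(=O)c(O)co1 | starting material
2 | methyl 5-hydroxy-4-oxo-4H-pyran-2-carboxylate | COC(=O)c1cc(=O)c(O)co1 | intermediate
3 | methyl 4-oxo-5-(trifluoromethylsulfonyloxy)-4H-pyran-2-carboxylate | COC(=O)c1cc(=O)c(OS(=O)(=O)C(F)(F)F)co1 | intermediate
4 | 4-(4,4,5,5-tetramethyl-1,3,2-dioxaborolan-2-yl)phenol | CC1(C)OB(OC1(C)C)c1ccc(O)cc1 | starting material
5 | triisopropyl[4-(4,4,5,5-tetramethyl-1,3,2-dioxaborolan-2-yl)phenoxy]silane | CC1(C)OB(OC1(C)C)c1ccc(O[Si](C(C)C)(C(C)C)C(C)C)cc1 | intermediate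
6 | methyl 4-oxo-5-[4-(triisopropylsilyloxy)phenyl]-4H-pyran-2-carboxylate | COC(=O)c1cc(=O)c(-c2ccc(O[Si](C(C)C)(C(C)C)C(C)C)cc2)co1 | intermediate
7 | 4-oxo-5-[4-(triisopropylsilyloxy)phenyl]-4H-pyran-2-carboxylic acid | OC(=O)c1cc(=O)c(-c2ccc(O[Si](C(C)C)(C(C)C)C(C)C)cc2)co1 | intermediate
8 | 4-oxo-5-[4-(triisopropylsilyloxy)phenyl]-4H-pyran-2-carbonyl chloride | ClC(=O)c1cc(=O)c(-c2ccc(O[Si](C(C)C)(C(C)C)C(C)C)cc2)co1 | intermediate (not isolated)
9 | 2-diazo-1-{4-oxo-5-[4-(triisopropylsilyloxy)phenyl]-4H-pyran-2-yl}ethanone | [N-]=[N+]=CC(=O)c1cc(=O)c(-c2ccc(O[Si](C(C)C)(C(C)C)C(C)C)cc2)co1 | intermediate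
10 | ethyl 4-methylpent-3-enoate | CCOC(=O)CC=C(C)C | starting material
11 | lithium 1,1-dibromo-5-methylhexa-1,4-dien-2-olate | [Li+].[O-]C(CC=C(C)C)=C(Br)Br | intermediate (not isolated)
12 | lithium 5-methylhex-4-en-1-yn-1-olate | [Li+].[O-]C#CCC=C(C)C | intermediate (not isolated)
13 | triisopropyl[(5-methylhex-4-en-1-yn-1-yl)oxy]silane | CC(C)=CCC#CO[Si](C(C)C)(C(C)C)C(C)C | intermediate
14 | 2-{4-oxo-5-[4-(triisopropylsilyloxy)phenyl]-4H-pyran-2-yl}ethenone | O=C=Cc1cc(=O)c(-c2ccc(O[Si](C(C)C)(C(C)C)C(C)C)cc2)co1 | intermediate (not isolated)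
15 | 2-(3-methylbut-2-enyl)-4-{4-oxo-5-[4-(triisopropylsilyloxy)phenyl]-4H-pyran-2-yl}-3-(triisopropylsilyloxy)cyclobut-2-en-1-one (racemic at C4) | O=C1C(CC=C(C)C)=C(O[Si](C(C)C)(C(C)C)C(C)C)C1c1cc(=O)c(-c2ccc(O[Si](C(C)C)(C(C)C)C(C)C)cc2)co1 | intermediate (not isolated)
16 | (3E)-2-(3-methylbut-2-enyl)-4-{4-oxo-5-[4-(triisopropylsilyloxy)phenyl]-4H-pyran-2-yl}-3-(triisopropylsilyloxy)buta-1,3-dien-1-one | O=C=C(CC=C(C)C)/C(O[Si](C(C)C)(C(C)C)C(C)C)=C\c1cc(=O)c(-c2ccc(O[Si](C(C)C)(C(C)C)C(C)C)cc2)co1 | intermediate (not isolated)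
17 | 6-(3-methylbut-2-enyl)-7-(triisopropylsilyloxy)-3-[4-(triisopropylsilyloxy)phenyl]-4aH-chromene-4,5-dione (racemic at C4a) | O=C1C(CC=C(C)C)=C(O[Si](C(C)C)(C(C)C)C(C)C)C=C2OC=C(c3ccc(O[Si](C(C)C)(C(C)C)C(C)C)cc3)C(=O)C21 | intermediate (not isolated)
18 | 5-hydroxy-6-(3-methylbut-2-enyl)-7-(triisopropylsilyloxy)-3-[4-(triisopropylsilyloxy)phenyl]-4H-chromen-4-one | CC(C)=CCc1c(O[Si](C(C)C)(C(C)C)C(C)C)cc2occ(-c3ccc(O[Si](C(C)C)(C(C)C)C(C)C)cc3)c(=O)c2c1O | intermediate
19 | 5-methoxy-6-(3-methylbut-2-enyl)-7-(triisopropylsilyloxy)-3-[4-(triisopropylsilyloxy)phenyl]-4H-chromen-4-one | CC(C)=CCc1c(O[Si](C(C)C)(C(C)C)C(C)C)cc2occ(-c3ccc(O[Si](C(C)C)(C(C)C)C(C)C)cc3)c(=O)c2c1OC | intermediate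
20 | 7-hydroxy-5-methoxy-6-(3-methylbut-2-enyl)-3-[4-(triisopropylsilyloxy)phenyl]-4H-chromen-4-one | CC(C)=CCc1c(O)cc2occ(-c3ccc(O[Si](C(C)C)(C(C)C)C(C)C)cc3)c(=O)c2c1OC | intermediate
21 | 7-hydroxy-8-(hydroxymethyl)-5-methoxy-6-(3-methylbut-2-enyl)-3-[4-(triisopropylsilyloxy)phenyl]-4H-chromen-4-one (present as its magnesium salt) | CC(C)=CCc1c(O)c(CO)c2occ(-c3ccc(O[Si](C(C)C)(C(C)C)C(C)C)cc3)c(=O)c2c1OC | intermediate (not isolated)
22 | 7-hydroxy-5-methoxy-6-(3-methylbut-2-enyl)-4-oxo-3-[4-(triisopropylsilyloxy)phenyl]-4H-chromene-8-carbaldehyde | CC(C)=CCc1c(O)c(C=O)c2occ(-c3ccc(O[Si](C(C)C)(C(C)C)C(C)C)cc3)c(=O)c2c1OC | intermediate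
23 | 5-methoxy-6-(3-methylbut-2-enyl)-4-oxo-7-(triisopropylsilyloxy)-3-[4-(triisopropylsilyloxy)phenyl]-4H-chromene-8-carbaldehyde | CC(C)=CCc1c(O[Si](C(C)C)(C(C)C)C(C)C)c(C=O)c2occ(-c3ccc(O[Si](C(C)C)(C(C)C)C(C)C)cc3)c(=O)c2c1OC | intermediate
24 | 5-methoxy-8-(2-methoxyethenyl)-6-(3-methylbut-2-enyl)-7-(triisopropylsilyloxy)-3-[4-(triisopropylsilyloxy)phenyl]-4H-chromen-4-one (E/Z mixture) | CC(C)=CCc1c(O[Si](C(C)C)(C(C)C)C(C)C)c(C=COC)c2occ(-c3ccc(O[Si](C(C)C)(C(C)C)C(C)C)cc3)c(=O)c2c1OC | intermediate (not isolated)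
25 | 2-{5-methoxy-6-(3-methylbut-2-enyl)-4-oxo-7-(triisopropylsilyloxy)-3-[4-(triisopropylsilyloxy)phenyl]-4H-chromen-8-yl}acetaldehyde | CC(C)=CCc1c(O[Si](C(C)C)(C(C)C)C(C)C)c(CC=O)c2occ(-c3ccc(O[Si](C(C)C)(C(C)C)C(C)C)cc3)c(=O)c2c1OC | intermediate
26 | 8-[(2R)-2-hydroxy-3-methylbut-3-enyl]-5-methoxy-6-(3-methylbut-2-enyl)-7-(triisopropylsilyloxy)-3-[4-(triisopropylsilyloxy)phenyl]-4H-chromen-4-one | C=C(C)[C@H](O)Cc1c(O[Si](C(C)C)(C(C)C)C(C)C)c(CC=C(C)C)c(OC)c2c(=O)c(-c3ccc(O[Si](C(C)C)(C(C)C)C(C)C)cc3)coc12 | intermediate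
27 | 7-hydroxy-8-[(2R)-2-hydroxy-3-methylbut-3-enyl]-3-(4-hydroxyphenyl)-5-methoxy-6-(3-methylbut-2-enyl)-4H-chromen-4-one (CNP0324832.1) | C=C(C)[C@H](O)Cc1c(O)c(CC=C(C)C)c(OC)c2c(=O)c(-c3ccc(O)cc3)coc12 | target

Total step count: 15. Longest linear sequence: 13 steps (steps 1, 2, 4, 5, 6, 8, 9, 10, 11, 12, 13, 14, 15, from comenic acid).

Steps most likely to fail

1. Step 8 (Proposed new method). The pyranone or the product may compete for light and photorearrange, the electron-poor ketene may dimerize before the alkyne traps it, or the 6π closure onto the cross-conjugated pyranone double bond may be too slow. The fallback uses known chemistry and buys ring A instead of building it. It cannot branch from a numbered compound, because none of compounds 1–17 contains ring A. It sets out from purchased genistein (5,7-dihydroxy-3-(4-hydroxyphenyl)-4H-chromen-4-one, O=c1c(-c2ccc(O)cc2)coc2cc(O)cc(O)c12) and comes back to the route at compound 18. Silylation of the two non-chelated hydroxyls (i-Pr3SiCl, imidazole, DMF, rt) should give 5-hydroxy-7-(triisopropylsilyloxy)-3-[4-(triisopropylsilyloxy)phenyl]-4H-chromen-4-one F1. Iodination ortho to the free chelated 5-OH (N-iodosuccinimide, DMF, rt) should give 5-hydroxy-6-iodo-7-(triisopropylsilyloxy)-3-[4-(triisopropylsilyloxy)phenyl]-4H-chromen-4-one F2. Stille coupling of F2 with tributyl(3-methylbut-2-enyl)stannane (Pd(PPh3)4, DMF, 80 °C) should then give 18.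

2. Step 14. Facial selectivity may be poor when a small 2-propenyl nucleophile adds to an unbranched aldehyde, and the enolizable arylacetaldehyde may be partly lost to self-condensation. The fallback sets out from aldehyde 25 and comes back at 26, setting the stereocenter by reduction instead of addition. Ligand-free Nozaki–Hiyama–Kishi coupling (2-iodopropene, CrCl2, NiCl2 (cat.), DMF, rt) should give racemic 8-(2-hydroxy-3-methylbut-3-enyl)-5-methoxy-6-(3-methylbut-2-enyl)-7-(triisopropylsilyloxy)-3-[4-(triisopropylsilyloxy)phenyl]-4H-chromen-4-one F3. Oxidation (Dess–Martin periodinane, NaHCO3, CH2Cl2, 0 °C) should give 5-methoxy-8-(3-methyl-2-oxobut-3-enyl)-6-(3-methylbut-2-enyl)-7-(triisopropylsilyloxy)-3-[4-(triisopropylsilyloxy)phenyl]-4H-chromen-4-one F4. Corey–Bakshi–Shibata reduction with the (S)-2-methyl oxazaborolidine and catecholborane (toluene, −78 °C) should then give 26: the 2-propenyl group acts as the large substituent, which places hydride on the Si face of the enone carbonyl and gives (R), while the unreactive chromone carbonyl is spared.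

3. Step 7. The lithium carbenoid base may deprotonate the doubly activated α-position of the β,γ-unsaturated ester instead of adding to its carbonyl group. The fallback sets out from ester 10 and comes back at ynolate 12, and so at 13, by oxidizing an acetylide instead of homologating the ester. Reduction (i-Bu2AlH, CH2Cl2, −78 °C) should give 4-methylpent-3-enal F5, used crude. Dibromoolefination (CBr4, PPh3, CH2Cl2, 0 °C) should give 1,1-dibromo-5-methylhexa-1,4-diene F6. Treatment with n-BuLi (2.1 equiv, THF, −78 °C) should give lithium 5-methylhex-4-en-1-yn-1-ide F7 (Corey–Fuchs sequence). Oxidation of F7 with t-BuOOLi (from t-BuOOH and LiN(SiMe3)2, THF, −78 → 0 °C) should give ynolate 12, which is silylated with i-Pr3SiOTf to 13.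

Further compounds
F1 | step 8 | 5-hydroxy-7-(triisopropylsilyloxy)-3-[4-(triisopropylsilyloxy)phenyl]-4H-chromen-4-one | O=c1c(-c2ccc(O[Si](C(C)C)(C(C)C)C(C)C)cc2)coc2cc(O[Si](C(C)C)(C(C)C)C(C)C)cc(O)c12
F2 | step 8 | 5-hydroxy-6-iodo-7-(triisopropylsilyloxy)-3-[4-(triisopropylsilyloxy)phenyl]-4H-chromen-4-one | O=c1c(-c2ccc(O[Si](C(C)C)(C(C)C)C(C)C)cc2)coc2cc(O[Si](C(C)C)(C(C)C)C(C)C)c(I)c(O)c12
F3 | step 14 | racemic 8-(2-hydroxy-3-methylbut-3-enyl)-5-methoxy-6-(3-methylbut-2-enyl)-7-(triisopropylsilyloxy)-3-[4-(triisopropylsilyloxy)phenyl]-4H-chromen-4-one | C=C(C)C(O)Cc1c(O[Si](C(C)C)(C(C)C)C(C)C)c(CC=C(C)C)c(OC)c2c(=O)c(-c3ccc(O[Si](C(C)C)(C(C)C)C(C)C)cc3)coc12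
F4 | step 14 | 5-methoxy-8-(3-methyl-2-oxobut-3-enyl)-6-(3-methylbut-2-enyl)-7-(triisopropylsilyloxy)-3-[4-(triisopropylsilyloxy)phenyl]-4H-chromen-4-one | C=C(C)C(=O)Cc1c(O[Si](C(C)C)(C(C)C)C(C)C)c(CC=C(C)C)c(OC)c2c(=O)c(-c3ccc(O[Si](C(C)C)(C(C)C)C(C)C)cc3)coc12
F5 | step 7 | 4-methylpent-3-enal | CC(C)=CCC=O
F6 | step 7 | 1,1-dibromo-5-methylhexa-1,4-diene | CC(C)=CCC=C(Br)Br
F7 | step 7 | lithium 5-methylhex-4-en-1-yn-1-ide | [Li+].[C-]#CCC=C(C)C
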